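**Retrosynthetic overview**
- Target ⇐ desilylation and C8 tigloylation of a ten-membered 8-hydroxy α-methylene lactone.
- Key step: SmI2 ketyl-radical addition of a C8 enal to C7 of a preformed α-(acetoxymethyl)butenolide closes the ten-membered ring, forms C7–C8, sets C7/C8, and loss of acetate unveils C11=C13.
- Seco-enal ⇐ Ni/Cr coupling at C3–C4 of a (Z)-iodoalkenyl butenolide with a β-silyloxy aldehyde, then C3 acetylation.
- Butenolide (first ring) ⇐ ring-closing metathesis of a 2-(acetoxymethyl)acrylate ester; the (Z)-iodoalkene ⇐ Red-Al/I2 on the enynol from asymmetric alkynylation of crotonaldehyde.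
- Aldehyde partner ⇐ Keck allylation, silylation and oxidative cleavage of the enal from propanal and glyoxal mono(dimethyl acetal). Ring order: butenolide, then the ten-membered ring.

Locants C1–C15 in the Why lines are those of the target's germacranolide skeleton (C6 lactone O-carbon, C7, C8 tiglate carbon, C9=C10 with C14 methyl, C1 carbinol, C2, C3 acetate carbon, C4=C5 with C15 hydroxymethyl, C11=C13 methylene, C12 carbonyl). TBS = tert-butyldimethylsilyl.

**Step 1**
Reactants: 1 prop-2-yn-1-ol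
Product: 2 tert-butyldimethyl(prop-2-yn-1-yloxy)silane
Conditions: TBSCl, imidazole, CH2Cl2, 0 °C → rt
Reagents that add atoms: tert-butyldimethylsilyl chloride, CC(C)(C)[Si](C)(C)Cl
Why: Standard silyl ether formation protects the future C15 hydroxyl so that only the C6 hydroxyl can direct the later hydroalumination.

**Step 2**
Reactants: 2 tert-butyldimethyl(prop-2-yn-1-yloxy)silane; 3 (2E)-but-2-enal
Product: 5 (2E,4S)-7-(TBS-oxy)hept-2-en-5-yn-4-ol, via alkynyl(methyl)zinc 4 (not isolated)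
Conditions: ZnMe2 (2.9 equiv), (R,R)-ProPhenol (10 mol%), Ph3P=O (20 mol%), toluene, 0 °C; then 3, 4 °C; aq. NH4Cl
Reagents that add atoms: none
Why: Trost ProPhenol–zinc asymmetric alkynylation, in which the dinuclear zinc complex delivers the zinc acetylide 4 to the Re face of the enal in 1,2-fashion and so sets 4S (the future C6); the ligand antipode is used if the facial sense is found reversed.

**Step 3**
Reactants: 5 (2E,4S)-7-(TBS-oxy)hept-2-en-5-yn-4-ol
Product: 7 (2Z,4S,5E)-1-(TBS-oxy)-2-iodohepta-2,5-dien-4-ol, via vinylaluminate 6 (not isolated)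
Conditions: NaAlH2(OCH2CH2OMe)2 (Red-Al, 1.6 equiv), THF, −20 → 0 °C; then I2, −78 °C; aq. potassium sodium tartrate, Na2S2O3
Reagents that add atoms: iodine, II
Why: Hydroxyl-directed trans-hydroalumination puts hydride on C5 and aluminium on C4 in the five-membered aluminate 6, and iodinolysis with retention gives the Z-iodoalkene (C6 cis to iodine) that later fixes the 4Z geometry, leaving the propenyl group and the carbinol centre untouched.

**Step 4**
Reactants: 8 2-(bromomethyl)prop-2-enoic acid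
Product: 9 2-(acetoxymethyl)prop-2-enoic acid
Conditions: KOAc, AcOH, 60 °C
Reagents that add atoms: potassium acetate, CC(=O)[O-].[K+]
Why: Acetate displaces the very reactive allylic bromide (SN2, or the degenerate SN2′), and acetic acid as solvent keeps the substrate carboxyl protonated so it does not compete.

**Step 5**
Reactants: 7 (2Z,4S,5E)-1-(TBS-oxy)-2-iodohepta-2,5-dien-4-ol; 9 2-(acetoxymethyl)prop-2-enoic acid
Product: 10 (2Z,4S,5E)-1-(TBS-oxy)-2-iodohepta-2,5-dien-4-yl 2-(acetoxymethyl)prop-2-enoate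
Conditions: DCC, DMAP (5 mol%), CH2Cl2, 0 °C
Reagents that add atoms: none
Why: Steglich esterification acylates the secondary alcohol with retention at C6, the low DMAP loading limiting attack on the acetoxymethyl acrylate.

**Step 6**
Reactants: 10 (2Z,4S,5E)-1-(TBS-oxy)-2-iodohepta-2,5-dien-4-yl 2-(acetoxymethyl)prop-2-enoate
Product: 11 (5S)-3-(acetoxymethyl)-5-[(1Z)-2-iodo-3-(TBS-oxy)prop-1-en-1-yl]furan-2(5H)-one
Conditions: second-generation Grubbs catalyst RuCl2(=CHPh)(H2IMes)(PCy3) (5 mol%), toluene (0.01 M), 80 °C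
Reagents that add atoms: none
Why: Ring-closing metathesis, in which the ruthenium alkylidene loads on the propenyl group and closes onto the acrylate with loss of propene to give the butenolide, while the hindered trisubstituted iodoalkene stays out and C6 is untouched.

**Step 7**
Reactants: 12 propanal; 13 2,2-dimethoxyacetaldehyde
Product: 14 (2E)-4,4-dimethoxy-2-methylbut-2-enal
Conditions: pyrrolidine (10 mol%), propanoic acid (10 mol%), 2-propanol, 50 °C, slow addition of 12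
Reagents that add atoms: none
Why: Amine-catalysed cross-aldol condensation, in which the enamine of propanal adds to the non-enolisable glyoxal acetal and dehydration gives the thermodynamically preferred E-enal (C1 trans to C8).

**Step 8**
Reactants: 14 (2E)-4,4-dimethoxy-2-methylbut-2-enal
Product: 15 (4S,5E)-7,7-dimethoxy-5-methylhepta-1,5-dien-4-ol
Conditions: allyltributylstannane, (S)-BINOL (10 mol%), Ti(OiPr)4 (10 mol%), 4 Å MS, CH2Cl2, −20 °C; aq. NaHCO3
Reagents that add atoms: allyltributylstannane, C=CC[Sn](CCCC)(CCCC)CCCC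
Why: Keck asymmetric allylation, where the (S)-BINOL–titanium Lewis acid directs 1,2-addition of the allyl group to the Si face of the enal and sets 4S (the future C1) without disturbing the acetal.

**Step 9**
Reactants: 15 (4S,5E)-7,7-dimethoxy-5-methylhepta-1,5-dien-4-ol
Product: 16 (4S,5E)-4-(TBS-oxy)-7,7-dimethoxy-5-methylhepta-1,5-diene
Conditions: TBSCl, imidazole, DMF, rt
Reagents that add atoms: tert-butyldimethylsilyl chloride, CC(C)(C)[Si](C)(C)Cl
Why: Silyl ether formation under non-acidic conditions masks the C1 hydroxyl so that only the C8 carbinol is free for the later tigloylation.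

**Step 10**
Reactants: 16 (4S,5E)-4-(TBS-oxy)-7,7-dimethoxy-5-methylhepta-1,5-diene
Product: 17 (3S,4E)-3-(TBS-oxy)-6,6-dimethoxy-4-methylhex-4-enal
Conditions: OsO4 (2 mol%), NaIO4, 2,6-lutidine, dioxane/H2O, rt
Reagents that add atoms: sodium periodate (oxygen source, through OsO4), [Na+].[O-]I(=O)(=O)=O
Why: Lemieux–Johnson oxidative cleavage, in which OsO4 selects the unhindered terminal alkene over the trisubstituted alkene flanked by two oxygenated carbons, and the lutidine buffer preserves the acetal and the β-silyloxy aldehyde.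

**Step 11**
Reactants: 11 (5S)-3-(acetoxymethyl)-5-[(1Z)-2-iodo-3-(TBS-oxy)prop-1-en-1-yl]furan-2(5H)-one; 17 (3S,4E)-3-(TBS-oxy)-6,6-dimethoxy-4-methylhex-4-enal
Product: 18 (5R)-3-(acetoxymethyl)-5-[(1Z,3S,5S,6E)-3-hydroxy-8,8-dimethoxy-6-methyl-5-(TBS-oxy)-2-[(TBS-oxy)methyl]octa-1,6-dien-1-yl]furan-2(5H)-one
Conditions: CrCl2 (3 equiv), Kishi oxazoline–sulfonamide ligand (3.3 equiv, enantiomer directing Re-face addition), Et3N (3.3 equiv, premixed), NiCl2 (2 mol%), THF, rt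
Reagents that add atoms: none
Why: Nozaki–Hiyama–Kishi coupling, in which the alkenylchromium formed with retention of the Z geometry adds to the aldehyde in the presence of the lactone, acetate and silyl ethers, and the chiral sulfonamide on chromium directs Re-face attack to set 3S.

**Step 12**
Reactants: 18 (5R)-3-(acetoxymethyl)-5-[(1Z,3S,5S,6E)-3-hydroxy-8,8-dimethoxy-6-methyl-5-(TBS-oxy)-2-[(TBS-oxy)methyl]octa-1,6-dien-1-yl]furan-2(5H)-one
Product: 19 (5R)-5-[(1Z,3S,5S,6E)-3-acetoxy-8,8-dimethoxy-6-methyl-5-(TBS-oxy)-2-[(TBS-oxy)methyl]octa-1,6-dien-1-yl]-3-(acetoxymethyl)furan-2(5H)-one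
Conditions: Ac2O, pyridine, DMAP (cat.), CH2Cl2, 0 °C
Reagents that add atoms: acetic anhydride, CC(=O)OC(C)=O
Why: Acetylation of the only free hydroxyl installs the C3 acetate with retention, pyridine being too weak a base to epimerise the butenolide γ-carbon C6.

**Step 13**
Reactants: 19 (5R)-5-[(1Z,3S,5S,6E)-3-acetoxy-8,8-dimethoxy-6-methyl-5-(TBS-oxy)-2-[(TBS-oxy)methyl]octa-1,6-dien-1-yl]-3-(acetoxymethyl)furan-2(5H)-one
Product: 20 (5R)-5-[(1Z,3S,5S,6E)-3-acetoxy-6-methyl-8-oxo-5-(TBS-oxy)-2-[(TBS-oxy)methyl]octa-1,6-dien-1-yl]-3-(acetoxymethyl)furan-2(5H)-one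
Conditions: PPTS, acetone/H2O (10:1), rt
Reagents that add atoms: water, O
Why: Mild acetal hydrolysis frees the conjugated E-enal (C8) through the stabilised allylic oxocarbenium ion, under conditions that leave the TBS ethers and both acetates intact.

**Step 14**
Reactants: 20 (5R)-5-[(1Z,3S,5S,6E)-3-acetoxy-6-methyl-8-oxo-5-(TBS-oxy)-2-[(TBS-oxy)methyl]octa-1,6-dien-1-yl]-3-(acetoxymethyl)furan-2(5H)-one
Product: 21 (3aR,4R,5E,7S,9S,10Z,11aR)-4-hydroxy-6-methyl-3-methylidene-2-oxo-7-(TBS-oxy)-10-[(TBS-oxy)methyl]-2,3,3a,4,7,8,9,11a-octahydrocyclodeca[b]furan-9-yl acetate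
Conditions: SmI2 (2.2 equiv, 0.1 M in THF, syringe pump), THF (0.002 M in 20), −78 → −20 °C; aq. NH4Cl
Reagents that add atoms: none
Why: Proposed new method: SmI2 reduces the enal to a trivalent-samarium ketyl (an allyl-type radical whose C10 end is fully substituted, so it reacts at C8), which adds as a nucleophilic radical to C7 of the electron-poor butenolide from the H6 face, where allylic 1,3-strain at the Z-alkene holds the tether (giving the trans-fused lactone), with the samarium-bound oxygen turned toward the lactone carbonyl in a chelated ketyl–enoate-type transition state (giving 8R), after which a second electron forms the samarium enolate that expels acetate (E1cB) to unveil the C11=C13 methylene; the closest known chemistry is the SmI2 ketyl–olefin (aldehyde–unsaturated ester) reductive cyclisation and the SmI2-induced β-elimination of β-acyloxy enolates, here used for a ten-membered closure pre-organised by the butenolide, the Z-alkene and the E-enal.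

**Step 15**
Reactants: 21 (3aR,4R,5E,7S,9S,10Z,11aR)-4-hydroxy-6-methyl-3-methylidene-2-oxo-7-(TBS-oxy)-10-[(TBS-oxy)methyl]-2,3,3a,4,7,8,9,11a-octahydrocyclodeca[b]furan-9-yl acetate
Product: 22 (3aR,4R,5E,7S,9S,10Z,11aR)-9-acetoxy-6-methyl-3-methylidene-2-oxo-7-(TBS-oxy)-10-[(TBS-oxy)methyl]-2,3,3a,4,7,8,9,11a-octahydrocyclodeca[b]furan-4-yl (2E)-2-methylbut-2-enoate
Conditions: (E)-2-methylbut-2-enoyl chloride, pyridine, DMAP (cat.), CH2Cl2, 0 °C → rt
Reagents that add atoms: (E)-2-methylbut-2-enoyl chloride, C/C=C(\C)C(=O)Cl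
Why: DMAP-catalysed acylation of the only free hydroxyl with retention at C8 installs the tiglate, which as the stable E-ester does not isomerise.

**Step 16**
Reactants: 22 (3aR,4R,5E,7S,9S,10Z,11aR)-9-acetoxy-6-methyl-3-methylidene-2-oxo-7-(TBS-oxy)-10-[(TBS-oxy)methyl]-2,3,3a,4,7,8,9,11a-octahydrocyclodeca[b]furan-4-yl (2E)-2-methylbut-2-enoate
Product: 23 (3aR,4R,5E,7S,9S,10Z,11aR)-9-acetoxy-7-hydroxy-10-(hydroxymethyl)-6-methyl-3-methylidene-2-oxo-2,3,3a,4,7,8,9,11a-octahydrocyclodeca[b]furan-4-yl (2E)-2-methylbut-2-enoate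
Conditions: HF·pyridine, pyridine, THF, 0 °C → rt
Reagents that add atoms: none
Why: Buffered fluoride desilylation removes both TBS ethers under weakly acidic conditions that avoid acyl migration of the C3 acetate and spare the tiglate and the α-methylene lactone.

**Compound list**
1 | prop-2-yn-1-ol | C#CCO | starting material
2 | tert-butyldimethyl(prop-2-yn-1-yloxy)silane | C#CCO[Si](C)(C)C(C)(C)C | intermediate
3 | (2E)-but-2-enal | C/C=C/C=O | starting material
4 | methyl[3-(TBS-oxy)prop-1-yn-1-yl]zinc | C[Zn]C#CCO[Si](C)(C)C(C)(C)C | intermediate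
5 | (2E,4S)-7-(TBS-oxy)hept-2-en-5-yn-4-ol | C/C=C/[C@H](O)C#CCO[Si](C)(C)C(C)(C)C | intermediate
6 | sodium (5S)-2,2-bis(2-methoxyethoxy)-5-[(1E)-prop-1-en-1-yl]-3-[(TBS-oxy)methyl]-2,5-dihydro-1,2-oxaluminol-2-uide | [Na+].COCCO[Al-]1(OCCOC)O[C@@H](/C=C/C)C=C1CO[Si](C)(C)C(C)(C)C | intermediate
7 | (2Z,4S,5E)-1-(TBS-oxy)-2-iodohepta-2,5-dien-4-ol | C/C=C/[C@H](O)/C=C(\I)CO[Si](C)(C)C(C)(C)C | intermediate
8 | 2-(bromomethyl)prop-2-enoic acid | C=C(CBr)C(=O)O | starting material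
9 | 2-(acetoxymethyl)prop-2-enoic acid | C=C(COC(C)=O)C(=O)O | intermediate
10 | (2Z,4S,5E)-1-(TBS-oxy)-2-iodohepta-2,5-dien-4-yl 2-(acetoxymethyl)prop-2-enoate | C/C=C/[C@H](OC(=O)C(=C)COC(C)=O)/C=C(\I)CO[Si](C)(C)C(C)(C)C | intermediate
11 | (5S)-3-(acetoxymethyl)-5-[(1Z)-2-iodo-3-(TBS-oxy)prop-1-en-1-yl]furan-2(5H)-one | CC(=O)OCC1=C[C@@H](/C=C(\I)CO[Si](C)(C)C(C)(C)C)OC1=O | intermediate
12 | propanal | CCC=O | starting material
13 | 2,2-dimethoxyacetaldehyde | COC(OC)C=O | starting material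
14 | (2E)-4,4-dimethoxy-2-methylbut-2-enal | O=C/C(C)=C/C(OC)OC | intermediate
15 | (4S,5E)-7,7-dimethoxy-5-methylhepta-1,5-dien-4-ol | C=CC[C@H](O)/C(C)=C/C(OC)OC | intermediate
16 | (4S,5E)-4-(TBS-oxy)-7,7-dimethoxy-5-methylhepta-1,5-diene | C=CC[C@H](O[Si](C)(C)C(C)(C)C)/C(C)=C/C(OC)OC | intermediate
17 | (3S,4E)-3-(TBS-oxy)-6,6-dimethoxy-4-methylhex-4-enal | O=CC[C@H](O[Si](C)(C)C(C)(C)C)/C(C)=C/C(OC)OC | intermediate
18 | (5R)-3-(acetoxymethyl)-5-[(1Z,3S,5S,6E)-3-hydroxy-8,8-dimethoxy-6-methyl-5-(TBS-oxy)-2-[(TBS-oxy)methyl]octa-1,6-dien-1-yl]furan-2(5H)-one | CC(=O)OCC1=C[C@@H](/C=C(/CO[Si](C)(C)C(C)(C)C)[C@@H](O)C[C@H](O[Si](C)(C)C(C)(C)C)/C(C)=C/C(OC)OC)OC1=O | intermediate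
19 | (5R)-5-[(1Z,3S,5S,6E)-3-acetoxy-8,8-dimethoxy-6-methyl-5-(TBS-oxy)-2-[(TBS-oxy)methyl]octa-1,6-dien-1-yl]-3-(acetoxymethyl)furan-2(5H)-one | CC(=O)OCC1=C[C@@H](/C=C(/CO[Si](C)(C)C(C)(C)C)[C@@H](OC(C)=O)C[C@H](O[Si](C)(C)C(C)(C)C)/C(C)=C/C(OC)OC)OC1=O | intermediate
20 | (5R)-5-[(1Z,3S,5S,6E)-3-acetoxy-6-methyl-8-oxo-5-(TBS-oxy)-2-[(TBS-oxy)methyl]octa-1,6-dien-1-yl]-3-(acetoxymethyl)furan-2(5H)-one | CC(=O)OCC1=C[C@@H](/C=C(/CO[Si](C)(C)C(C)(C)C)[C@@H](OC(C)=O)C[C@H](O[Si](C)(C)C(C)(C)C)/C(C)=C/C=O)OC1=O | intermediate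
21 | (3aR,4R,5E,7S,9S,10Z,11aR)-4-hydroxy-6-methyl-3-methylidene-2-oxo-7-(TBS-oxy)-10-[(TBS-oxy)methyl]-2,3,3a,4,7,8,9,11a-octahydrocyclodeca[b]furan-9-yl acetate | C=C1C(=O)O[C@@H]2/C=C(/CO[Si](C)(C)C(C)(C)C)[C@@H](OC(C)=O)C[C@H](O[Si](C)(C)C(C)(C)C)/C(C)=C/[C@@H](O)[C@@H]12 | intermediate
22 | (3aR,4R,5E,7S,9S,10Z,11aR)-9-acetoxy-6-methyl-3-methylidene-2-oxo-7-(TBS-oxy)-10-[(TBS-oxy)methyl]-2,3,3a,4,7,8,9,11a-octahydrocyclodeca[b]furan-4-yl (2E)-2-methylbut-2-enoate | C=C1C(=O)O[C@@H]2/C=C(/CO[Si](C)(C)C(C)(C)C)[C@@H](OC(C)=O)C[C@H](O[Si](C)(C)C(C)(C)C)/C(C)=C/[C@@H](OC(=O)/C(C)=C/C)[C@@H]12 | intermediate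
23 | (3aR,4R,5E,7S,9S,10Z,11aR)-9-acetoxy-7-hydroxy-10-(hydroxymethyl)-6-methyl-3-methylidene-2-oxo-2,3,3a,4,7,8,9,11a-octahydrocyclodeca[b]furan-4-yl (2E)-2-methylbut-2-enoate | C=C1C(=O)O[C@@H]2/C=C(/CO)[C@@H](OC(C)=O)C[C@H](O)/C(C)=C/[C@@H](OC(=O)/C(C)=C/C)[C@@H]12 | target

**Step count**
Total: 16 steps. Longest linear sequence: 11 steps (steps 1, 2, 3, 5, 6, 11, 12, 13, 14, 15, 16).

**Three steps most likely to fail**

Step 14 (ring closure). The ten-membered closure may lose to pinacol dimerisation, plain reduction of the enal, or give little ring at all. The fallback sets out from 16 and 11 and comes back at 22: it keeps the ketyl addition for the C7–C8 bond but runs it between two molecules and closes the ring at C3–C4 instead. PPTS in wet acetone frees the enal of 16 to give (2E,4S)-4-(TBS-oxy)-3-methylhepta-2,6-dienal F1. SmI2 in THF then couples the ketyl of F1 with butenolide 11 by the same addition–elimination; the vinyl iodide is inert to SmI2 without HMPA. This gives (4R,5S)-4-[(1R,2E,4S)-1-hydroxy-3-methyl-4-(TBS-oxy)hepta-2,6-dien-1-yl]-5-[(1Z)-2-iodo-3-(TBS-oxy)prop-1-en-1-yl]-3-methylideneoxolan-2-one F2. (E)-2-Methylbut-2-enoyl chloride with pyridine and DMAP gives the C8 tiglate of this carbinol F3. OsO4/NaIO4 cleaves the terminal alkene to the iodo-aldehyde tiglate F4. An intramolecular Nozaki–Hiyama–Kishi reaction (CrCl2, NiCl2 cat., the same sulfonamide ligand, high dilution) closes the ring to the 9-hydroxy macrocycle (3aR,4R,5E,7S,9S,10Z,11aR)-9-hydroxy-6-methyl-3-methylidene-2-oxo-7-(TBS-oxy)-10-[(TBS-oxy)methyl]-2,3,3a,4,7,8,9,11a-octahydrocyclodeca[b]furan-4-yl (2E)-2-methylbut-2-enoate F5. Ac2O/pyridine converts it into 22.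

Step 11 (fragment coupling). The iodide is trisubstituted, the butenolide is base-sensitive, nickel may engage the allylic acetate, and ligand control at C3 may be modest. The fallback sets out from 11 and 17 and comes back at 18: C3 is set by ketone reduction instead of by the addition. A ligand-free coupling (CrCl2, NiCl2 cat., DMSO) gives the C3-epimeric mixture of 18 F6. Dess–Martin periodinane oxidises it to the (Z)-enone, the 3-oxo analogue of 18 F7. (R)-2-Methyl-CBS-oxazaborolidine with catecholborane in toluene at −78 °C reduces the ketone, the alkenyl group acting as the large substituent, and returns 18 with 3S.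

Step 15 (esterification at C8). Acylation with retention gives 22 only from the 8R carbinol; if the ketyl in step 14 closes through its other face, the product is the C8 epimer. The fallback sets out from 20 and comes back at 22: step 14 then delivers (3aR,4S,5E,7S,9S,10Z,11aR)-4-hydroxy-6-methyl-3-methylidene-2-oxo-7-(TBS-oxy)-10-[(TBS-oxy)methyl]-2,3,3a,4,7,8,9,11a-octahydrocyclodeca[b]furan-9-yl acetate F8, and a Mitsunobu esterification with (E)-2-methylbut-2-enoic acid, PPh3 and DIAD in toluene at 0 °C installs the tiglate with inversion to give 22.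

**Further compounds**
F1 | step 14 | (2E,4S)-4-(TBS-oxy)-3-methylhepta-2,6-dienal | C=CC[C@H](O[Si](C)(C)C(C)(C)C)/C(C)=C/C=O
F2 | step 14 | (4R,5S)-4-[(1R,2E,4S)-1-hydroxy-3-methyl-4-(TBS-oxy)hepta-2,6-dien-1-yl]-5-[(1Z)-2-iodo-3-(TBS-oxy)prop-1-en-1-yl]-3-methylideneoxolan-2-one | C=C1C(=O)O[C@H](/C=C(\I)CO[Si](C)(C)C(C)(C)C)[C@H]1[C@H](O)/C=C(\C)[C@@H](O[Si](C)(C)C(C)(C)C)CC=C
F3 | step 14 | C8 (2E)-2-methylbut-2-enoate of F2 | C=C1C(=O)O[C@H](/C=C(\I)CO[Si](C)(C)C(C)(C)C)[C@H]1[C@H](OC(=O)/C(C)=C/C)/C=C(\C)[C@@H](O[Si](C)(C)C(C)(C)C)CC=C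
F4 | step 14 | iodo-aldehyde tiglate (terminal CH=CH2 of F3 cut to CHO) | C=C1C(=O)O[C@H](/C=C(\I)CO[Si](C)(C)C(C)(C)C)[C@H]1[C@H](OC(=O)/C(C)=C/C)/C=C(\C)[C@@H](O[Si](C)(C)C(C)(C)C)CC=O
F5 | step 14 | (3aR,4R,5E,7S,9S,10Z,11aR)-9-hydroxy-6-methyl-3-methylidene-2-oxo-7-(TBS-oxy)-10-[(TBS-oxy)methyl]-2,3,3a,4,7,8,9,11a-octahydrocyclodeca[b]furan-4-yl (2E)-2-methylbut-2-enoate | C=C1C(=O)O[C@@H]2/C=C(/CO[Si](C)(C)C(C)(C)C)[C@@H](O)C[C@H](O[Si](C)(C)C(C)(C)C)/C(C)=C/[C@@H](OC(=O)/C(C)=C/C)[C@@H]12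
F6 | step 11 | C3-epimeric mixture of 18 (3RS carbinol) | CC(=O)OCC1=C[C@@H](/C=C(/CO[Si](C)(C)C(C)(C)C)C(O)C[C@H](O[Si](C)(C)C(C)(C)C)/C(C)=C/C(OC)OC)OC1=O
F7 | step 11 | (Z)-enone, 3-oxo analogue of 18 | CC(=O)OCC1=C[C@@H](/C=C(/CO[Si](C)(C)C(C)(C)C)C(=O)C[C@H](O[Si](C)(C)C(C)(C)C)/C(C)=C/C(OC)OC)OC1=O
F8 | step 15 | (3aR,4S,5E,7S,9S,10Z,11aR)-4-hydroxy-6-methyl-3-methylidene-2-oxo-7-(TBS-oxy)-10-[(TBS-oxy)methyl]-2,3,3a,4,7,8,9,11a-octahydrocyclodeca[b]furan-9-yl acetate (C8 epimer of 21) | C=C1C(=O)O[C@@H]2/C=C(/CO[Si](C)(C)C(C)(C)C)[C@@H](OC(C)=O)C[C@H](O[Si](C)(C)C(C)(C)C)/C(C)=C/[C@H](O)[C@@H]12
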